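**Plan**

- Ring numbering used here: C1 (C=O), C2 (carries CH2CO2Me), C3 (=CH), C4 (CHOH), C5 (CH with the geranylgeranyl chain), C6 (CH2). The unit C6H2–C1(=O)–C2=C3 is the C6-protonated form of the cross-conjugated dienolate C6=C1(O−)–C2=C3, and C4/C5 are adjacent sp3 carbons with cis substituents: the pattern left by a thermal disrotatory 6π ring closure.
- Retrosynthesis: cut C4–C5 (retro-6π) to an acyclic trienolate C5=C6–C1(O−)=C2–C3=C4–OSi with (E) termini and the two alkenyl arms cis on the enolate double bond. Then cut C1–C6 (alkenylmagnesium + N-methoxy-N-methylamide), C2–CH2CO2Me (enolate alkylation), and the bond from C5 to the first chain carbon (ethynyl + geranylgeranyl bromide).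
- Forward: a four-step amide fragment (C1–C4, side chain, (E)-silyl enol ether) and a three-step (E)-iodoalkene (C5, C6, chain) are joined by acylation. The only ring forms in one base-catalysed isomerisation, and desilylation ends the route.
- Stereochemistry: the cis C4/C5 relation comes from orbital symmetry acting on two (E) termini (enol ether from reductive silylation of an s-trans enal, alkenyl from syn hydrozirconation). The absolute sense comes from a chiral quaternary ammonium counter-ion of the trienolate; the chain alkenes come from (E,E,E)-geranylgeraniol.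

Key step: step 9

Assumption: (E,E,E)-geranylgeraniol, the amide ylide, aqueous 2,2-dimethoxyacetaldehyde, ethynylmagnesium bromide solution and [(Ph3P)CuH]6 are bought; the stereocentre between amide/ketone and ester in the acyclic intermediates is carried as a racemate because it becomes sp2 in the key step.

**Step 1**
Reactants: 1 N-methoxy-N-methyl-2-(triphenyl-λ5-phosphanylidene)acetamide; 2 2,2-dimethoxyacetaldehyde
Product: 3 (E)-N,4,4-trimethoxy-N-methylbut-2-enamide
Conditions: CH2Cl2, rt (2 used as its 60 wt% aqueous solution)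
Reagents that add atoms: none
Why: Wittig olefination with a carbonyl-stabilised ylide should give the (E)-alkene and tolerates the water that comes with the aldehyde, while the dimethyl acetal keeps the second aldehyde of glyoxal masked.

**Step 2**
Reactants: 3 (E)-N,4,4-trimethoxy-N-methylbut-2-enamide
Product: 4 (E)-N-methoxy-N-methyl-4-oxobut-2-enamide
Conditions: aq HCl (1 M), THF, 0 °C → rt
Reagents that add atoms: water O
Why: Acid-catalysed acetal hydrolysis frees the aldehyde without touching the N-methoxy-N-methylamide, and the alkene, conjugated on both sides, keeps its (E) geometry.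

**Step 3**
Reactants: 4 (E)-N-methoxy-N-methyl-4-oxobut-2-enamide
Product: 6 (E)-4-[tert-butyl(dimethyl)silyl]oxy-N-methoxy-N-methylbut-3-enamide, via copper enolate 5 (not isolated)
Conditions: [(Ph3P)CuH]6 (0.2 equiv), TBSCl (2 equiv), toluene, 0 °C → rt
Reagents that add atoms: tert-butyl(dimethyl)silyl chloride CC(C)(C)[Si](C)(C)Cl
Why: Reductive silylation of an enal, in which the copper hydride delivers hydride to the carbon beta to the aldehyde (the stronger of the two acceptors, so the amide stays) and O-silylation of the copper enolate formed from the s-trans enal should give mainly the (E)-silyl enol ether, one terminus of the later triene.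

**Step 4**
Reactants: 6 (E)-4-[tert-butyl(dimethyl)silyl]oxy-N-methoxy-N-methylbut-3-enamide; 7 methyl bromoacetate
Product: 9 methyl (4E)-5-[tert-butyl(dimethyl)silyl]oxy-3-[methoxy(methyl)carbamoyl]pent-4-enoate (racemic), via lithium dienolate 8 (not isolated)
Conditions: LiN(iPr)2 (1.05 equiv, commercial solution), THF, −78 °C; then 7, −78 → −40 °C
Reagents that add atoms: none
Why: Kinetic deprotonation alpha to the amide gives a dienolate that is alkylated at its alpha-carbon (the gamma-carbon carries the silyloxy group and the enol ether keeps its (E) geometry at −78 °C); the new stereocentre forms as a racemate and is erased in step 9.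

**Step 5**
Reactants: 10 (2E,6E,10E)-3,7,11,15-tetramethylhexadeca-2,6,10,14-tetraen-1-ol (geranylgeraniol)
Product: 11 (2E,6E,10E)-1-bromo-3,7,11,15-tetramethylhexadeca-2,6,10,14-tetraene (geranylgeranyl bromide)
Conditions: PBr3 (0.4 equiv), Et2O, −10 °C, dark; used crude
Reagents that add atoms: phosphorus tribromide BrP(Br)Br
Why: SN2 displacement at the activated primary allylic alcohol at low temperature should keep the (E) geometry of the adjacent alkene and avoid allylic transposition.

**Step 6**
Reactants: 11 geranylgeranyl bromide; 12 ethynylmagnesium bromide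
Product: 13 (4E,8E,12E)-5,9,13,17-tetramethyloctadeca-4,8,12,16-tetraen-1-yne
Conditions: CuCl (5 mol%), THF, 0 → 40 °C; 12 in threefold excess
Reagents that add atoms: none
Why: Copper-catalysed coupling of an alkynyl Grignard reagent with a primary allylic bromide proceeds by SN2 attack at the unhindered carbon and should give the skipped enyne with all chain alkenes intact, the excess acetylide suppressing double allylation.

**Step 7**
Reactants: 13 (4E,8E,12E)-5,9,13,17-tetramethyloctadeca-4,8,12,16-tetraen-1-yne
Product: 15 (1E,4E,8E,12E)-1-iodo-5,9,13,17-tetramethyloctadeca-1,4,8,12,16-pentaene, via alkenylzirconocene chloride 14 (not isolated)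
Conditions: Cp2Zr(H)Cl (1.3 equiv), THF, rt; then I2 (1.3 equiv), 0 °C
Reagents that add atoms: iodine [I][I]
Why: Hydrozirconation adds Zr–H syn and anti-Markovnikov to the terminal alkyne much faster than to trisubstituted alkenes, and iodinolysis of the carbon–zirconium bond with retention gives the (E)-iodoalkene that becomes the second triene terminus.

**Step 8**
Reactants: 15 (1E,4E,8E,12E)-1-iodo-5,9,13,17-tetramethyloctadeca-1,4,8,12,16-pentaene; 9 methyl (4E)-5-[tert-butyl(dimethyl)silyl]oxy-3-[methoxy(methyl)carbamoyl]pent-4-enoate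
Product: 19 methyl (5E,8E,12E,16E)-3-[(E)-2-[tert-butyl(dimethyl)silyl]oxyethenyl]-9,13,17,21-tetramethyl-4-oxodocosa-5,8,12,16,20-pentaenoate (racemic), via alkenyllithium 16 (not isolated), via alkenylmagnesium bromide 17 (not isolated), via magnesium N,O-chelate 18 (not isolated)
Conditions: t-BuLi (2.0 equiv), Et2O, −78 °C; MgBr2·OEt2 (1.1 equiv), −78 → −40 °C; 9 in THF, −40 → −10 °C; cold pH 7 phosphate buffer
Reagents that add atoms: none
Why: Iodine–lithium exchange with retention, transmetalation to the less basic Grignard reagent and acyl substitution at the N-methoxy-N-methylamide, whose chelated tetrahedral adduct prevents over-addition, should give the enone, since amides of this type in succinic half esters are known to react ahead of the methyl ester.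

**Step 9**
Reactants: 19 methyl (5E,8E,12E,16E)-3-[(E)-2-[tert-butyl(dimethyl)silyl]oxyethenyl]-9,13,17,21-tetramethyl-4-oxodocosa-5,8,12,16,20-pentaenoate
Product: 22 methyl 2-[(3R,4R)-3-[tert-butyl(dimethyl)silyl]oxy-6-oxo-4-[(2E,6E,10E)-3,7,11,15-tetramethylhexadeca-2,6,10,14-tetraen-1-yl]cyclohex-1-en-1-yl]acetate, via trienolate 20 (not isolated), via cyclohexadienolate 21 (not isolated)
Conditions: N-(9-anthracenylmethyl)-O-allylcinchoninium or -cinchonidinium bromide (10 mol%, using the pseudo-enantiomer that gives (3R,4R)-22), CsOH·H2O (20 mol%, solid), toluene/CH2Cl2 7:3, −45 °C; AcOH at −45 °C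
Reagents that add atoms: none
Why: Proposed new method: hydroxide carried into the organic phase by the chiral ammonium ion reversibly removes the hydrogen at C3 of 19 (alpha to the ketone, allylic to the enol ether), the resulting cross-conjugated trienolate 20 (ion-paired with the cinchona-derived cation) undergoes a thermal disrotatory 6π-electrocyclisation across its two terminal carbons to the cyclohexadienolate 21, and C-protonation of 21 alpha to the oxygen-bearing carbon gives the conjugated enone 22, so that the overall change is an isomerisation catalytic in base. The closest known reaction types are the oxy-anion-accelerated 6π-electrocyclisation of 3-oxidohexatrienes to cyclohexenones, which runs below room temperature once the trienolate exists, and the enantioselective 6π-electrocyclisation of 2-azapentadienyl anions held as ion pairs by chiral quaternary ammonium phase-transfer catalysts; a carbocyclic trienolate has not been closed under such control. The six-membered carbocycle is closed in the six-centre disrotatory mode by joining the silyloxy-bearing enol-ether terminus to the beta-carbon of the enone arm, the other four ring atoms being the enolate carbon, its alpha-carbon and the two inner alkene carbons. Both stereocentres are created here: the cis relation follows from orbital symmetry because the silyloxy group and the geranylgeranyl chain both sit on (E) termini and rotate outward together, and the absolute sense should be set by the cation, which lies over one face of the planar O–C=C–C=C dienolate segment and leaves only the other face open to the enone arm. The step needs (a) the enolate double bond with the two alkenyl arms cis, (b) (E) geometry at both termini, (c) ring closure that outruns gamma-deprotonation at the doubly allylic CH2 of the chain and saponification of the methyl ester, and (d) protonation at the carbon alpha to the carbonyl. Point (a) is secured because the two enolate geometries interconvert through 19 and only the productive one is drained, (b) is built into 19 by steps 3 and 7, (c) rests on the higher kinetic acidity of the C3 hydrogen, the low temperature and the substoichiometric solid base, and (d) on the fact that the cross-conjugated dienolate 21 has a single nucleophilic carbon.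

**Step 10**
Reactants: 22 methyl 2-[(3R,4R)-3-[tert-butyl(dimethyl)silyl]oxy-6-oxo-4-[(2E,6E,10E)-3,7,11,15-tetramethylhexadeca-2,6,10,14-tetraen-1-yl]cyclohex-1-en-1-yl]acetate
Product: 23 methyl 2-[(3R,4R)-3-hydroxy-6-oxo-4-[(2E,6E,10E)-3,7,11,15-tetramethylhexadeca-2,6,10,14-tetraen-1-yl]cyclohex-1-en-1-yl]acetate
Conditions: HF·pyridine, pyridine, THF, 0 °C → rt
Reagents that add atoms: none
Why: Fluoride cleaves the allylic silyl ether under buffered weakly acidic conditions, so that the gamma-hydroxy enone is not exposed to base (no enolisation at the carbinol carbon, no elimination) and both stereocentres are kept.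

**Compound list**

1 | N-methoxy-N-methyl-2-(triphenyl-λ5-phosphanylidene)acetamide | CON(C)C(=O)C=P(c1ccccc1)(c1ccccc1)c1ccccc1 | starting material
2 | 2,2-dimethoxyacetaldehyde | COC(OC)C=O | starting material
3 | (E)-N,4,4-trimethoxy-N-methylbut-2-enamide | CON(C)C(=O)/C=C/C(OC)OC | intermediate
4 | (E)-N-methoxy-N-methyl-4-oxobut-2-enamide | CON(C)C(=O)/C=C/C=O | intermediate
5 | copper (E)-enolate formed from 4 by hydride addition (Ph3P ligand not drawn) | CON(C)C(=O)C/C=C/O[Cu] | intermediate
6 | (E)-4-[tert-butyl(dimethyl)silyl]oxy-N-methoxy-N-methylbut-3-enamide | CON(C)C(=O)C/C=C/O[Si](C)(C)C(C)(C)C | intermediate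
7 | methyl bromoacetate | COC(=O)CBr | starting material
8 | lithium dienolate of 6 (deprotonated alpha to the amide; (E)-enol ether kept) | CON(C)C(O[Li])=C/C=C/O[Si](C)(C)C(C)(C)C | intermediate
9 | methyl (4E)-5-[tert-butyl(dimethyl)silyl]oxy-3-[methoxy(methyl)carbamoyl]pent-4-enoate (racemic) | COC(=O)CC(/C=C/O[Si](C)(C)C(C)(C)C)C(=O)N(C)OC | intermediate
10 | (2E,6E,10E)-3,7,11,15-tetramethylhexadeca-2,6,10,14-tetraen-1-ol (geranylgeraniol) | OC/C=C(\C)CC/C=C(\C)CC/C=C(\C)CCC=C(C)C | starting material
11 | (2E,6E,10E)-1-bromo-3,7,11,15-tetramethylhexadeca-2,6,10,14-tetraene | BrC/C=C(\C)CC/C=C(\C)CC/C=C(\C)CCC=C(C)C | intermediate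
12 | ethynylmagnesium bromide | C#C[Mg]Br | starting material
13 | (4E,8E,12E)-5,9,13,17-tetramethyloctadeca-4,8,12,16-tetraen-1-yne | C#CC/C=C(\C)CC/C=C(\C)CC/C=C(\C)CCC=C(C)C | intermediate
14 | chlorobis(cyclopentadienyl)[(1E,4E,8E,12E)-5,9,13,17-tetramethyloctadeca-1,4,8,12,16-pentaen-1-yl]zirconium | Cl[Zr](C1C=CC=C1)(C1C=CC=C1)/C=C/C/C=C(\C)CC/C=C(\C)CC/C=C(\C)CCC=C(C)C | intermediate
15 | (1E,4E,8E,12E)-1-iodo-5,9,13,17-tetramethyloctadeca-1,4,8,12,16-pentaene | I/C=C/C/C=C(\C)CC/C=C(\C)CC/C=C(\C)CCC=C(C)C | intermediate
16 | [(1E,4E,8E,12E)-5,9,13,17-tetramethyloctadeca-1,4,8,12,16-pentaen-1-yl]lithium | [Li]/C=C/C/C=C(\C)CC/C=C(\C)CC/C=C(\C)CCC=C(C)C | intermediate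
17 | [(1E,4E,8E,12E)-5,9,13,17-tetramethyloctadeca-1,4,8,12,16-pentaen-1-yl]magnesium bromide | Br[Mg]/C=C/C/C=C(\C)CC/C=C(\C)CC/C=C(\C)CCC=C(C)C | intermediate
18 | bromomagnesium alkoxide of the tetrahedral adduct of 17 to the amide of 9 (N,O-chelate) | COC(=O)CC(/C=C/O[Si](C)(C)C(C)(C)C)C(O[Mg]Br)(N(C)OC)/C=C/C/C=C(\C)CC/C=C(\C)CC/C=C(\C)CCC=C(C)C | intermediate
19 | methyl (5E,8E,12E,16E)-3-[(E)-2-[tert-butyl(dimethyl)silyl]oxyethenyl]-9,13,17,21-tetramethyl-4-oxodocosa-5,8,12,16,20-pentaenoate (racemic) | COC(=O)CC(/C=C/O[Si](C)(C)C(C)(C)C)C(=O)/C=C/C/C=C(\C)CC/C=C(\C)CC/C=C(\C)CCC=C(C)C | intermediate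
20 | trienolate of 19, 4-oxido-3,5-diene with the two alkenyl arms cis on the enolate double bond (anion drawn; counter-ion is the ammonium cation of the catalyst) | COC(=O)C/C(/C=C/O[Si](C)(C)C(C)(C)C)=C(\[O-])/C=C/C/C=C(\C)CC/C=C(\C)CC/C=C(\C)CCC=C(C)C | intermediate
21 | (3R,4R)-cyclohexadienolate, the enolate of 22 toward the ring CH2 (anion drawn; same counter-ion) | COC(=O)CC1=C[C@H](O[Si](C)(C)C(C)(C)C)[C@H](C/C=C(\C)CC/C=C(\C)CC/C=C(\C)CCC=C(C)C)C=C1[O-] | intermediate
22 | methyl 2-[(3R,4R)-3-[tert-butyl(dimethyl)silyl]oxy-6-oxo-4-[(2E,6E,10E)-3,7,11,15-tetramethylhexadeca-2,6,10,14-tetraen-1-yl]cyclohex-1-en-1-yl]acetate | COC(=O)CC1=C[C@H](O[Si](C)(C)C(C)(C)C)[C@H](C/C=C(\C)CC/C=C(\C)CC/C=C(\C)CCC=C(C)C)CC1=O | intermediate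
23 | methyl 2-[(3R,4R)-3-hydroxy-6-oxo-4-[(2E,6E,10E)-3,7,11,15-tetramethylhexadeca-2,6,10,14-tetraen-1-yl]cyclohex-1-en-1-yl]acetate (hydroxyl and chain cis) | COC(=O)CC1=C[C@H](O)[C@H](C/C=C(\C)CC/C=C(\C)CC/C=C(\C)CCC=C(C)C)CC1=O | target

**Totals**

Total step count: 10. Longest linear sequence: 7 steps (steps 1, 2, 3, 4, 8, 9, 10).

**Steps most likely to fail**

Step 9 (Proposed new method). The ion pair may discriminate poorly between the two senses of disrotation. Phase-transfer deprotonation may be slow, so that ester hydrolysis or gamma-enolisation of the product at the silyloxy carbon competes. The fallback uses known chemistry, sets out from 19 and returns at 23. Ketone 19 is treated with KN(SiMe3)2 (0.95 equiv) in THF at −78 → −20 °C and quenched with AcOH at −78 °C. The oxy-anion-accelerated electrocyclisation then runs without chiral control, through the potassium salts of the same anions 20 and 21, and should give the racemic cis silyl ether F1. HF·pyridine gives the racemic alcohol F2. A lipase from Burkholderia cepacia with vinyl acetate in tert-butyl methyl ether at 30 °C, stopped just past half conversion, resolves it. The empirical rule for lipase acylation of secondary alcohols predicts that the (3S,4S)-enantiomer is acylated to the acetate F3, so that 23 remains as the unreacted alcohol and is separated by chromatography.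

Step 3. Trapping of the copper enolate may give poor control of enol ether geometry, and 1,2-reduction of the aldehyde may compete. The fallback sets out from 4 and returns at 6. Hydrogenation of 4 (H2, Pd/C, EtOAc) gives N-methoxy-N-methyl-4-oxobutanamide F4. Soft enolisation (TBSOTf, Et3N, CH2Cl2, −78 → 0 °C) gives 6 together with its (Z)-isomer F5. The isomers are separated on AgNO3-impregnated silica, and F5 is hydrolysed back to F4 (oxalic acid, wet THF) and recycled.

Step 8. The basic organometallic may enolise 9 alpha to the amide instead of adding, or attack the methyl ester. The fallback sets out from 9 (with 15) and returns at 19. Cp2Zr(H)Cl (1.5 equiv, THF, rt) reduces the N-methoxy-N-methylamide selectively to methyl (4E)-5-[tert-butyl(dimethyl)silyl]oxy-3-formylpent-4-enoate F6, leaving the ester. Nozaki–Hiyama–Kishi coupling of F6 with 15 (CrCl2, NiCl2 cat., DMF, rt) gives the allylic alcohols F7 as a diastereomer mixture. Dess–Martin oxidation (NaHCO3-buffered CH2Cl2, 0 °C) gives 19.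

**Further compounds**

F1 | step 9 | racemic cis methyl 2-[3-[tert-butyl(dimethyl)silyl]oxy-6-oxo-4-geranylgeranylcyclohex-1-en-1-yl]acetate (both enantiomers drawn) | COC(=O)CC1=C[C@H](O[Si](C)(C)C(C)(C)C)[C@H](C/C=C(\C)CC/C=C(\C)CC/C=C(\C)CCC=C(C)C)CC1=O.COC(=O)CC1=C[C@@H](O[Si](C)(C)C(C)(C)C)[C@@H](C/C=C(\C)CC/C=C(\C)CC/C=C(\C)CCC=C(C)C)CC1=O
F2 | step 9 | racemic cis methyl 2-[3-hydroxy-6-oxo-4-geranylgeranylcyclohex-1-en-1-yl]acetate (both enantiomers drawn) | COC(=O)CC1=C[C@H](O)[C@H](C/C=C(\C)CC/C=C(\C)CC/C=C(\C)CCC=C(C)C)CC1=O.COC(=O)CC1=C[C@@H](O)[C@@H](C/C=C(\C)CC/C=C(\C)CC/C=C(\C)CCC=C(C)C)CC1=O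
F3 | step 9 | methyl 2-[(3S,4S)-3-acetoxy-6-oxo-4-[(2E,6E,10E)-3,7,11,15-tetramethylhexadeca-2,6,10,14-tetraen-1-yl]cyclohex-1-en-1-yl]acetate | COC(=O)CC1=C[C@@H](OC(C)=O)[C@@H](C/C=C(\C)CC/C=C(\C)CC/C=C(\C)CCC=C(C)C)CC1=O
F4 | step 3 | N-methoxy-N-methyl-4-oxobutanamide | CON(C)C(=O)CCC=O
F5 | step 3 | (Z)-4-[tert-butyl(dimethyl)silyl]oxy-N-methoxy-N-methylbut-3-enamide | CON(C)C(=O)C/C=C\O[Si](C)(C)C(C)(C)C
F6 | step 8 | methyl (4E)-5-[tert-butyl(dimethyl)silyl]oxy-3-formylpent-4-enoate (racemic) | COC(=O)CC(C=O)/C=C/O[Si](C)(C)C(C)(C)C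
F7 | step 8 | methyl (5E,8E,12E,16E)-3-[(E)-2-[tert-butyl(dimethyl)silyl]oxyethenyl]-4-hydroxy-9,13,17,21-tetramethyldocosa-5,8,12,16,20-pentaenoate (diastereomer mixture) | COC(=O)CC(/C=C/O[Si](C)(C)C(C)(C)C)C(O)/C=C/C/C=C(\C)CC/C=C(\C)CC/C=C(\C)CCC=C(C)C
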